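**Plan**
- Retrosynthesis: the ester C–O bonds at C9 and C3 and the C7–C11 bond are cut first. Ring B is then opened at C6=C7 (aldol condensation of a C6 aldehyde with the C7 methyl of a C8 methyl ketone). Ring A is finally cut at C3–C4 and C5–C10 (Diels–Alder).
- Enabling feature: ring A (C1–C5, C10) carries cis methyls on neighbouring C4 and C5, and quaternary C5 holds C6 cis to the C10–C9 bond. The methyl pair is that of (E)-2-methylbut-2-enal; the cis C6/C9 relation (the cis ring fusion) is the endo adduct with an (E)-1-substituted butadiene (C3, C2, C1, C10 carrying C9–C8–C7 as a masked methyl ketone).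
- Forward: diene from a ketal ester; ring A by the enantioselective [4+2]; C3 oxygenation on the monocycle; ring B by deketalisation and aldol condensation; then C9 oxygenation, C7 isopropenylation, C6–C7 saturation and the angelate.
- Stereochemistry: C4, C5 and C10 from the cycloaddition (dienophile geometry, endo rule, chiral oxazaborolidinium). C3 by hydride from the α face, then Mitsunobu inversion that also installs the senecioate. C9 by oxidation on the convex β face. C7 by axial protonation of the enolate, leaving isopropenyl equatorial.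

Key step: step 3

Assumption: eremophilane numbering is used throughout and α/β are relative, β being the face that carries the C5 methyl group; compounds 1, 3, 6, 11, 21 and 26 are bought.

**Route**

Step 1
Reactants: 1 ethyl 2-(2-methyl-1,3-dioxolan-2-yl)acetate
Product: 2 2-(2-methyl-1,3-dioxolan-2-yl)acetaldehyde
Conditions: i-Bu2AlH (1.05 equiv), CH2Cl2, −78 °C; MeOH, aq. KNa tartrate
Reagents that add atoms: none
Why: Partial reduction of an ester with diisobutylaluminium hydride, in which the tetrahedral aluminium hemiacetal should survive at −78 °C and release the aldehyde only on work-up, the ketal being inert.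

Step 2
Reactants: 3 allyl(diphenyl)phosphine oxide; 2 2-(2-methyl-1,3-dioxolan-2-yl)acetaldehyde
Product: 5 2-methyl-2-[(2E)-penta-2,4-dien-1-yl]-1,3-dioxolane, via lithiated phosphine oxide 4 (not isolated)
Conditions: 3, n-BuLi, THF–HMPA, −78 °C; then 2, −78 → 23 °C
Reagents that add atoms: n-butyllithium, [Li]CCCC (lithium kept only in intermediate 4)
Why: Horner–Wittig olefination, in which 4 adds through its α-carbon to the aldehyde and loses diphenylphosphinate, which in THF–HMPA should give the (E)-configured new double bond; no stereocenter is formed.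

Step 3
Reactants: 5 2-methyl-2-[(2E)-penta-2,4-dien-1-yl]-1,3-dioxolane; 6 (E)-2-methylbut-2-enal
Product: 7 (1R,2S,6S)-1,6-dimethyl-2-[(2-methyl-1,3-dioxolan-2-yl)methyl]cyclohex-3-ene-1-carbaldehyde
Conditions: (R)-3,3-diphenyl-1-(2-methylphenyl)tetrahydro-1H,3H-pyrrolo[1,2-c][1,3,2]oxazaborole (20 mol%), HNTf2 (18 mol%), 6 (2 equiv), CH2Cl2, −40 → −20 °C
Reagents that add atoms: none
Why: The formyl oxygen of 6 binds to boron of the N-protonated oxazaborolidine (s-trans enal, formyl C–H against the ring oxygen), and 5 adds in a concerted, asynchronous [4+2] in which the unsubstituted terminus C3 bonds first to the β-carbon C4 and the substituted terminus C10 then to the α-carbon C5; the closest known reaction type is the oxazaborolidinium-catalysed Diels–Alder reaction of 2-substituted enals with 1-substituted butadienes. Ring A closes as a cyclohexene by this cycloaddition, the only ring-forming event of the step. At C4 and C5 the (E)-geometry of 6 is transferred suprafacially, so the two methyl groups end cis; at C10 the endo position of the formyl group relative to the (E)-diene puts C6 cis to the C9 side chain, the later cis ring fusion. The absolute sense of all three centres should follow from the catalyst, one gem-phenyl group covering a face of the bound enal so that, by the accepted pre-transition-state model, the (R)-catalyst directs the diene to the Si face of the α-carbon. The step needs ortho regiochemistry, endo selectivity and one enantioface: the first comes from the larger HOMO coefficient at the unsubstituted terminus of a 1-alkyl diene meeting the β-carbon of the activated enal, the second from secondary overlap with the coordinated formyl group, the third from the catalyst. Because the trisubstituted dienophile is slow, 6 is used in excess and the oxazaborolidine is kept in slight excess over HNTf2 so that no free acid reaches the dioxolane of 5.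

Step 4
Reactants: 7 (1R,2S,6S)-1,6-dimethyl-2-[(2-methyl-1,3-dioxolan-2-yl)methyl]cyclohex-3-ene-1-carbaldehyde
Product: 8 2-{(1R,2S,6S)-1,6-dimethyl-2-[(2-methyl-1,3-dioxolan-2-yl)methyl]cyclohex-3-en-1-yl}-1,3-dioxolane
Conditions: TMSOCH2CH2OTMS, TMSOTf (cat.), CH2Cl2, −78 → −20 °C
Reagents that add atoms: 1,2-bis(trimethylsilyloxy)ethane, C[Si](C)(C)OCCO[Si](C)(C)C
Why: Acetalisation of a hindered aldehyde with the bis-silylated diol under silyl triflate catalysis; the formyl carbon is α-quaternary so nothing can epimerise, and the existing ketal can only exchange with the same diol.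

Step 5
Reactants: 8 bis-dioxolane of step 4
Product: 9 cyclohex-2-enone of 8 (C1=C2–C3=O; carbonyl at C3 next to C4, both dioxolanes kept)
Conditions: CrO3, 3,5-dimethylpyrazole, CH2Cl2, −20 °C
Reagents that add atoms: chromium trioxide, O=[Cr](=O)=O
Why: Allylic oxidation of a cyclohexene to the cyclohexenone with the CrO3–3,5-dimethylpyrazole complex; C3 is the only allylic methylene (C10–H is tertiary and flanked by quaternary C5 and the side chain), and oxygen should end at C3, next to the small CH(CH3), and not at C1, next to the ring carbon that carries the ketal chain.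

Step 6
Reactants: 9 enone of step 5
Product: 10 3β-allylic alcohol of 9 (OH cis to the C4 methyl, C1=C2 kept)
Conditions: i-Bu2AlH, toluene, −78 °C
Reagents that add atoms: none
Why: 1,2-Reduction of an enone with a bulky aluminium hydride, in which hydride should reach C3 from the α face, away from the axial C5 methyl and the C4 methyl (both β), so that the new C3 centre carries a β-hydroxyl.

Step 7
Reactants: 10 3β-allylic alcohol; 11 3-methylbut-2-enoic acid
Product: 12 allylic 3α-(3-methylbut-2-enoate) of the C1=C2 cyclohexene (ester trans to the C4 methyl)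
Conditions: 11, PPh3, DIAD, toluene, 0 → 23 °C
Reagents that add atoms: none
Why: Mitsunobu esterification, in which the carboxylate displaces the allylic oxyphosphonium group by SN2 with inversion; the leaving group is pseudoaxial and syn to the C5 methyl, so its departure relieves strain, and the open α face at C3 should take the nucleophile, which sets the 3α configuration of the target and installs the senecioate in one operation.

Step 8
Reactants: 12 allylic 3α-ester
Product: 13 saturated 3α-(3-methylbut-2-enoate) (cyclohexane, both dioxolanes kept)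
Conditions: H2 (1 atm), RhCl(PPh3)3 (10 mol%), benzene–EtOH, 23 °C
Reagents that add atoms: none
Why: Homogeneous hydrogenation with RhCl(PPh3)3, which should reduce the cis-disubstituted ring alkene and leave the trisubstituted, conjugated double bond of the ester; no stereocenter is formed.

Step 9
Reactants: 13 saturated bis-dioxolane ester
Product: 16 3α-(3-methylbut-2-enoyloxy)-10βH-eremophil-6-en-8-one (cis-fused), via keto aldehyde 14 (not isolated), via aldol 15 (not isolated)
Conditions: TsOH·H2O, acetone–H2O, 50 °C; then benzene, 80 °C (Dean–Stark)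
Reagents that add atoms: water, O
Why: Acid hydrolysis of both dioxolanes followed by intramolecular aldol condensation, in which only the C7 methyl can reach the non-enolisable C6 aldehyde through a six-membered ring; C10 is not α to a carbonyl, so the cis fusion from step 3 is kept, and the ester tolerates the acid.

Step 10
Reactants: 16 bicyclic enone
Product: 19 9β-(tert-butyldimethylsilyloxy)-3α-(3-methylbut-2-enoyloxy)-10βH-eremophil-6-en-8-one, via silyl dienol ether 17 (not isolated), via silyloxy epoxide 18 (not isolated)
Conditions: TBSOTf, Et3N, CH2Cl2, 0 °C; then dimethyldioxirane, acetone–CH2Cl2, −40 → 23 °C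
Reagents that add atoms: tert-butyldimethylsilyl triflate, CC(C)(C)[Si](C)(C)OS(=O)(=O)C(F)(F)F; dimethyldioxirane, CC1(C)OO1
Why: Rubottom oxidation, in which enolisation can only go toward C9 because C5 is quaternary, the electron-rich C8=C9 bond of 17 is epoxidised ahead of the electron-poor enone and enoate double bonds, attack comes from the convex β face (ring A covers the α face), and the 1,4-silyl shift of 18 leaves the 9β-silyloxy ketone, which is also the equatorial C9 epimer.

Step 11
Reactants: 19 9β-silyloxy enone
Product: 20 7-iodo derivative of 19 (2-iodoenone, iodine on C7)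
Conditions: I2, pyridine, CH2Cl2, 23 °C
Reagents that add atoms: iodine, II
Why: α-Iodination of an enone by a Baylis–Hillman-type sequence (pyridine adds to C6, the enolate is iodinated at C7, pyridine is lost); the β,β-disubstituted enoate of the C3 ester does not accept pyridine.

Step 12
Reactants: 20 7-iodo enone; 21 4,4,5,5-tetramethyl-2-(prop-1-en-2-yl)-1,3,2-dioxaborolane
Product: 22 9β-(tert-butyldimethylsilyloxy)-3α-(3-methylbut-2-enoyloxy)-10βH-eremophila-6,11-dien-8-one
Conditions: 21, Pd(PPh3)4 (5 mol%), K3PO4, 1,4-dioxane–H2O, 60 °C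
Reagents that add atoms: none
Why: Suzuki–Miyaura coupling of a 2-iodoenone with an alkenylboronate, which forms the C7–C11 bond without touching a stereocenter (C9, if it equilibrates under the base, settles in the equatorial 9β form).

Step 13
Reactants: 22 cross-conjugated dienone
Product: 24 9β-(tert-butyldimethylsilyloxy)-3α-(3-methylbut-2-enoyloxy)-10βH-eremophil-11-en-8-one (7β-isopropenyl), via lithium enolate 23 (not isolated)
Conditions: LiBH(s-Bu)3 (1.1 equiv), THF, −78 °C; then AcOH, −78 °C
Reagents that add atoms: lithium tri-sec-butylborohydride, [Li+].CCC(C)[BH-](C(C)CC)C(C)CC (lithium kept only in intermediate 23)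
Why: Conjugate reduction of a β-unsubstituted cyclohexenone, in which hydride adds to C6 and dienolate 23 is protonated kinetically at the α-carbon C7 and not at C12; axial protonation from the α face should leave the isopropenyl group equatorial (β), since protonation from the β face would force it syn-axial to C4.

Step 14
Reactants: 24 silyl ether
Product: 25 9β-hydroxy-3α-(3-methylbut-2-enoyloxy)-10βH-eremophil-11-en-8-one
Conditions: HF·pyridine, THF, 0 → 23 °C
Reagents that add atoms: none
Why: Fluoride cleavage of a silyl ether under buffered, non-basic conditions, chosen so that C7 and C9 (both α to the C8 ketone) are not enolised and the isopropenyl double bond does not move into conjugation.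

Step 15
Reactants: 25 9β-hydroxy ketone; 26 (Z)-2-methylbut-2-enoic acid (angelic acid)
Product: 28 target, 9β-[(Z)-2-methylbut-2-enoyloxy]-3α-(3-methylbut-2-enoyloxy)-10βH-eremophil-11-en-8-one, via mixed anhydride 27 (not isolated)
Conditions: 26, 2,4,6-trichlorobenzoyl chloride, Et3N, toluene, 23 °C, filter; then 25, toluene, 80 °C
Reagents that add atoms: 2,4,6-trichlorobenzoyl chloride, O=C(Cl)c1c(Cl)cc(Cl)cc1Cl (atoms kept only in intermediate 27)
Why: Yamaguchi-type esterification, in which the alcohol attacks the less hindered angeloyl carbonyl of 27 in the absence of free base or nucleophilic catalyst, conditions that should keep the (Z)-geometry of the angelate and the C7 and C9 configurations.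

**Compound list**
1 | ethyl 2-(2-methyl-1,3-dioxolan-2-yl)acetate | CCOC(=O)CC1(C)OCCO1 | starting material
2 | 2-(2-methyl-1,3-dioxolan-2-yl)acetaldehyde | O=CCC1(C)OCCO1 | intermediate
3 | allyl(diphenyl)phosphine oxide | C=CCP(=O)(c1ccccc1)c1ccccc1 | starting material
4 | lithiated allyl(diphenyl)phosphine oxide | [Li+].C=C[CH-]P(=O)(c1ccccc1)c1ccccc1 | intermediate (not isolated)
5 | 2-methyl-2-[(2E)-penta-2,4-dien-1-yl]-1,3-dioxolane | CC1(C/C=C/C=C)OCCO1 | intermediate
6 | (E)-2-methylbut-2-enal | C/C=C(\C)C=O | starting material
7 | (1R,2S,6S)-1,6-dimethyl-2-[(2-methyl-1,3-dioxolan-2-yl)methyl]cyclohex-3-ene-1-carbaldehyde | O=C[C@@]1(C)[C@@H](CC2(C)OCCO2)C=CC[C@@H]1C | intermediate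
8 | 1,3-dioxolane acetal of 7 | O1CCOC1[C@@]1(C)[C@@H](CC2(C)OCCO2)C=CC[C@@H]1C | intermediate
9 | C1=C2–C3=O enone of 8 | O1CCOC1[C@@]1(C)[C@@H](CC2(C)OCCO2)C=CC(=O)[C@@H]1C | intermediate
10 | 3β-allylic alcohol (OH cis to C4 methyl) | O1CCOC1[C@@]1(C)[C@@H](CC2(C)OCCO2)C=C[C@H](O)[C@@H]1C | intermediate
11 | 3-methylbut-2-enoic acid | CC(C)=CC(=O)O | starting material
12 | allylic 3α-(3-methylbut-2-enoate) | O1CCOC1[C@@]1(C)[C@@H](CC2(C)OCCO2)C=C[C@@H](OC(=O)C=C(C)C)[C@@H]1C | intermediate
13 | saturated 3α-(3-methylbut-2-enoate) | O1CCOC1[C@@]1(C)[C@@H](CC2(C)OCCO2)CC[C@@H](OC(=O)C=C(C)C)[C@@H]1C | intermediate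
14 | keto aldehyde (C6 formyl, C8 methyl ketone) | O=C[C@@]1(C)[C@@H](CC(C)=O)CC[C@@H](OC(=O)C=C(C)C)[C@@H]1C | intermediate (not isolated)
15 | aldol, 6-hydroxy-8-ketone (C6 epimers) | O=C1CC(O)[C@@]2(C)[C@H](CC[C@@H](OC(=O)C=C(C)C)[C@@H]2C)C1 | intermediate (not isolated)
16 | 3α-(3-methylbut-2-enoyloxy)-10βH-eremophil-6-en-8-one | O=C1C=C[C@@]2(C)[C@H](CC[C@@H](OC(=O)C=C(C)C)[C@@H]2C)C1 | intermediate
17 | 8-(tert-butyldimethylsilyloxy)-6,8-diene (silyl dienol ether of 16) | CC(C)(C)[Si](C)(C)OC=1C=C[C@@]2(C)[C@H](CC[C@@H](OC(=O)C=C(C)C)[C@@H]2C)C=1 | intermediate (not isolated)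
18 | 8β,9β-epoxide of 17 | C1=C[C@@]2(C)[C@H](CC[C@@H](OC(=O)C=C(C)C)[C@@H]2C)[C@H]3O[C@@]13O[Si](C)(C)C(C)(C)C | intermediate (not isolated)
19 | 9β-(tert-butyldimethylsilyloxy)-3α-(3-methylbut-2-enoyloxy)-10βH-eremophil-6-en-8-one | C1=C[C@@]2(C)[C@H](CC[C@@H](OC(=O)C=C(C)C)[C@@H]2C)[C@@H](O[Si](C)(C)C(C)(C)C)C1=O | intermediate
20 | 7-iodo derivative of 19 | IC1=C[C@@]2(C)[C@H](CC[C@@H](OC(=O)C=C(C)C)[C@@H]2C)[C@@H](O[Si](C)(C)C(C)(C)C)C1=O | intermediate
21 | 4,4,5,5-tetramethyl-2-(prop-1-en-2-yl)-1,3,2-dioxaborolane | C=C(C)B1OC(C)(C)C(C)(C)O1 | starting material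
22 | 9β-silyloxy-3α-acyloxy-10βH-eremophila-6,11-dien-8-one | C=C(C)C1=C[C@@]2(C)[C@H](CC[C@@H](OC(=O)C=C(C)C)[C@@H]2C)[C@@H](O[Si](C)(C)C(C)(C)C)C1=O | intermediate
23 | lithium 7,11-dien-8-olate from 22 | [Li+].C=C(C)C=1C[C@@]2(C)[C@H](CC[C@@H](OC(=O)C=C(C)C)[C@@H]2C)[C@@H](O[Si](C)(C)C(C)(C)C)C=1[O-] | intermediate (not isolated)
24 | 9β-silyloxy-3α-acyloxy-10βH-eremophil-11-en-8-one (7β-isopropenyl) | C=C(C)[C@H]1C[C@@]2(C)[C@H](CC[C@@H](OC(=O)C=C(C)C)[C@@H]2C)[C@@H](O[Si](C)(C)C(C)(C)C)C1=O | intermediate
25 | 9β-hydroxy-3α-(3-methylbut-2-enoyloxy)-10βH-eremophil-11-en-8-one | C=C(C)[C@H]1C[C@@]2(C)[C@H](CC[C@@H](OC(=O)C=C(C)C)[C@@H]2C)[C@@H](O)C1=O | intermediate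
26 | (Z)-2-methylbut-2-enoic acid | C/C=C(/C)C(=O)O | starting material
27 | (Z)-2-methylbut-2-enoic 2,4,6-trichlorobenzoic anhydride | C/C=C(/C)C(=O)OC(=O)c1c(Cl)cc(Cl)cc1Cl | intermediate (not isolated)
28 | CNP0164025.2 | C=C(C)[C@H]1C[C@@]2(C)[C@H](CC[C@@H](OC(=O)C=C(C)C)[C@@H]2C)[C@@H](OC(=O)/C(C)=C\C)C1=O | target

**Count and risks**
Total: 15 steps. Longest linear sequence: 15 steps (1 to 28); 3, 6, 11, 21 and 26 enter as bought partners.

Step 5. The oxidant may deliver oxygen to the other end of the allylic system (C1) after hydrogen loss at C3, or attack the tertiary C10–H, so that regioisomeric enones form. The fallback sets out from 8: SeO2 (cat.) with t-BuOOH in CH2Cl2 hydroxylates by an ene reaction followed by a [2,3]-sigmatropic shift, which returns oxygen to the carbon that lost hydrogen and so cannot transpose. The C3 alcohol should arise as 10, as its C3 epimer (the 3α-allylic alcohol F1), or as both. Dess–Martin oxidation of the crude alcohol in CH2Cl2 converges on enone 9, where the route is rejoined.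

Step 7. The activated alcohol may eliminate to a cyclohexadiene, or the carboxylate may attack C1 in an SN2′ sense, instead of inverting C3. The fallback sets out from 9 and replaces inversion by reagent control. Corey–Bakshi–Shibata reduction with (S)-2-methyl-CBS-oxazaborolidine and catecholborane in toluene at −78 °C, taking the branched C4 side as the large group, should deliver hydride to the β face and give the 3α-allylic alcohol F2 (the same structure as F1). Acylation with 3-methylbut-2-enoyl chloride, pyridine and catalytic DMAP in CH2Cl2 then gives 12, where the route is rejoined.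

Step 13. Dienolate 23 may be protonated from the more open β face, which gives the axial 7α-isopropenyl epimer, or at C12, which gives the conjugated isopropylidene ketone; base equilibration cannot repair this because it drains into the conjugated isomer. The fallback sets out from 19 and forms the C7 stereocenter by C–C bond formation on the convex face. LiBH(s-Bu)3 in THF at −78 °C reduces the unsubstituted enone to the lithium 7-en-8-olate F3. Acetone (with ZnCl2) is then added, and the electrophile should enter from the β face to give the 7β-(2-hydroxypropan-2-yl) ketone F4. Dehydration with SOCl2 and pyridine at −20 °C should remove a methyl hydrogen by E2, since H7 is axial on the concave α face and hard to reach. This gives 24, where the route is rejoined without 20 and 22.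

**Further compounds**
F1 | step 5 | 3α-allylic alcohol, C3 epimer of 10 | O1CCOC1[C@@]1(C)[C@@H](CC2(C)OCCO2)C=C[C@@H](O)[C@@H]1C
F2 | step 7 | 3α-allylic alcohol, C3 epimer of 10 (same structure as F1) | O1CCOC1[C@@]1(C)[C@@H](CC2(C)OCCO2)C=C[C@@H](O)[C@@H]1C
F3 | step 13 | lithium 7-en-8-olate from conjugate reduction of 19 | [Li+].C=1C[C@@]2(C)[C@H](CC[C@@H](OC(=O)C=C(C)C)[C@@H]2C)[C@@H](O[Si](C)(C)C(C)(C)C)C=1[O-]
F4 | step 13 | 7β-(2-hydroxypropan-2-yl)-9β-silyloxy-3α-acyloxy-10βH-eremophilan-8-one | CC(C)(O)[C@H]1C[C@@]2(C)[C@H](CC[C@@H](OC(=O)C=C(C)C)[C@@H]2C)[C@@H](O[Si](C)(C)C(C)(C)C)C1=O
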